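Readings and results are calculated from invented constants; scatter was added.

Millimolar was the unit of the quantity I wanted, and two rates gave it: the making of L by D -> L, k1·D, and its loss by D + L -> E, k2·D·L, with L as a concentration. Their ratio is k2·L/k1, with D and time both gone.

the same everywhere: D 10 mM
- south-east: J 1.2 equiv (fed, over 20 min); run made earlier; the fed solution adds 0.25 times the starting volume
- flask: J 0.600 equiv (fed, over 20 min); the fed solution adds 0.25 times the starting volume; time 2.5 h
south-east run (percent of the D charged)

| time / min | L / % | G / % | D / % |
|---|---|---|---|
| 4.00 | 10.4 | 1.2 | 79.1 |
| 8.00 | 13.8 | 4.6 | 58.4 |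
| 12.0 | 11.8 | 11.6 | 44.1 |
| 15.0 | 10.4 | 14.9 | 36.7 |

(standard deviation of a reading: 0.5 percentage points)
- a species is counted by the D in it: one E counts as two
- charges are per starting volume, the dose included; the dosed solution carries all of it
- steps under discussion: D -> L; D + L -> E; J + L -> G
- time, not beyond 2.5 h, at which the flask holds most L
- the amount of L, in percent of the D charged, at that time
- the first time at which L reaches 7.8%, in the same percent, in min

So I counted events in the south-east run between 4.00 min and 12.0 min. By balance E rose 23 percentage points, so D + L -> E took 12 points of D, since one E counts as two. D fell 35 points, which left 23 points for D -> L, and the ratio was 0.496. L averaged 1.13 mM after dilution, so I read Λ = k1/k2 as 2.28 mM, the concentration of L at which the loss to E equals the making: the steady-state level of L against that loss.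

J + L -> G adds a further loss, so I took Λ as a ceiling on the concentration of L. A percent of the charge counts amount, and the volume grows, so at its full volume the flask's ceiling was 28.5% of the charge, more than the south-east top reading of 13.8%. The flask gets half the J of that run, so I put its peak between these two values.

The forecast said 14.6% at 0.165 h, reaching the level at 2.3 min: “J stays in excess of the remaining L, so there is no late maximum”. The flask gave 15.5% at 0.174 h, reaching the level at 2.18 min.

    D → L (k = 7.80 × 10⁻⁴ s⁻¹)
    D + L → E (k = 0.340 M⁻¹ s⁻¹)
    J + L → G (k = 0.420 M⁻¹ s⁻¹)

That peak lay inside my bracket and below the ceiling. Λ contains no charge, so for a neighbouring flask, the same recipe with 40 mM of D, I kept 2.28 mM, which at full volume is 7.13% of its charge; L there peaked lower than that, at 5.03%.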